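**Retrosynthetic overview**
- Target 18 comes from tetralinol 16 by acid-only operations (E1 dehydration, then acidolysis); every ester is tert-butyl and the catechol is a diphenylmethylene ketal, so no base is needed after ring B exists.
- The strategy rests on ring B (C1–C2–C3–C4–C4a–C8a): C1 lies between ring A and C4 of the pyrone, C4 is the ortho carbon at the aldehyde oxidation level, and C2/C3 form a trans-succinate. Cutting C1–C2 and C3–C4 therefore gives the photoenol (a hydroxy-o-quinodimethane) of aldehyde 13 and fumarate 14.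
- Aldehyde 13 is assembled at the C1 methylene by Suzuki coupling of aryl boronate 5 (from 6-bromoveratraldehyde 1) with pyronylmethyl bromide 12.
- Bromide 12 derives from 4-methyl-2-pyrone-6-carboxylic acid 10, itself made from ethyl senecioate 6 and diethyl oxalate 7.
- Ring order: the pyrone ring (step 5) and the protecting dioxole (step 2) first, ring A bought, ring B last (step 9).

Key step: step 9

Assumption: (R,R)-TADDOL is taken as the ligand enantiomer that leads to 1R; if the sense of induction proves opposite, the (S,S) ligand is used with nothing else changed.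

Step 1
Reactants: 1 2-bromo-4,5-dimethoxybenzaldehyde
Product: 2 2-bromo-4,5-dihydroxybenzaldehyde
Conditions: BBr3 (3 equiv), CH2Cl2, −78 °C to 23 °C; H2O quench
Reagents that add atoms: none
Why: BBr3 demethylation of both aryl methyl ethers should proceed with the aldehyde and aryl bromide intact, the boron-bound catechol being hydrolysed on quench.

Step 2
Reactants: 2 2-bromo-4,5-dihydroxybenzaldehyde; 3 dichlorodiphenylmethane
Product: 4 6-bromo-2,2-diphenyl-1,3-benzodioxole-5-carbaldehyde
Conditions: Ph2O, 175 °C, N2 sweep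
Reagents that add atoms: none
Why: Double O-alkylation of the catechol by the ionizable benzhydrylic dichloride (ketal formation) should close the 2,2-diphenyl-1,3-dioxole, with HCl leaving as gas and the aldehyde tolerated as in the parent protocatechualdehyde case.

Step 3
Reactants: 4 6-bromo-2,2-diphenyl-1,3-benzodioxole-5-carbaldehyde
Product: 5 2,2-diphenyl-6-(4,4,5,5-tetramethyl-1,3,2-dioxaborolan-2-yl)-1,3-benzodioxole-5-carbaldehyde
Conditions: B2pin2, Pd(dppf)Cl2 (5 mol%), KOAc, 1,4-dioxane, 85 °C
Reagents that add atoms: bis(pinacolato)diboron, CC1(C)OB(OC1(C)C)B1OC(C)(C)C(C)(C)O1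
Why: Miyaura borylation should work well because the ortho formyl group speeds oxidative addition and acetate is too weak a base to start Suzuki homocoupling or harm the aldehyde.

Step 4
Reactants: 6 ethyl 3-methylbut-2-enoate; 7 diethyl oxalate
Product: 8 potassium (2Z,4Z)-1,6-diethoxy-4-methyl-1,6-dioxohexa-2,4-dien-2-olate
Conditions: KOEt (1.05 equiv), Et2O/EtOH, 0 °C to 23 °C; salt filtered
Reagents that add atoms: potassium ethoxide, CC[O-].[K+]
Why: In this vinylogous Claisen condensation the dienolate from γ-deprotonation of the senecioate acylates the non-enolizable oxalate at the γ-carbon, and precipitation of the conjugated potassium enolate should pull the equilibrium forward.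

Step 5
Reactants: 8 potassium (2Z,4Z)-1,6-diethoxy-4-methyl-1,6-dioxohexa-2,4-dien-2-olate
Product: 10 4-methyl-2-oxo-2H-pyran-6-carboxylic acid, via ethyl 4-methyl-2-oxo-2H-pyran-6-carboxylate 9 (not isolated)
Conditions: conc. HCl, 95 °C; cool, filter
Reagents that add atoms: water, O
Why: Acid frees the enol, whose oxygen lactonizes onto the distal ester to close the six-membered 2-pyrone (the alkene geometry equilibrates through the keto tautomer), and the acid-stable pyrone then survives hydrolysis of the remaining ethyl ester.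

Step 6
Reactants: 10 4-methyl-2-oxo-2H-pyran-6-carboxylic acid
Product: 11 tert-butyl 4-methyl-2-oxo-2H-pyran-6-carboxylate
Conditions: tert-butyl 2,2,2-trichloroacetimidate (2 equiv), BF3·OEt2 (cat.), CH2Cl2/cyclohexane, 23 °C
Reagents that add atoms: tert-butyl 2,2,2-trichloroacetimidate, CC(C)(C)OC(=N)C(Cl)(Cl)Cl
Why: Acid-catalysed tert-butyl transfer from the imidate esterifies the acid without any nucleophile or base that could open the pyrone.

Step 7
Reactants: 11 tert-butyl 4-methyl-2-oxo-2H-pyran-6-carboxylate
Product: 12 tert-butyl 4-(bromomethyl)-2-oxo-2H-pyran-6-carboxylate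
Conditions: NBS (1.05 equiv), AIBN (cat.), PhCF3, 80 °C
Reagents that add atoms: N-bromosuccinimide, O=C1CCC(=O)N1Br
Why: Wohl–Ziegler bromination should select the C4 methyl because its radical is delocalized over the pyrone, while the ester-bearing, electron-poor ring resists ionic bromination in a non-polar medium.

Step 8
Reactants: 5 2,2-diphenyl-6-(4,4,5,5-tetramethyl-1,3,2-dioxaborolan-2-yl)-1,3-benzodioxole-5-carbaldehyde; 12 tert-butyl 4-(bromomethyl)-2-oxo-2H-pyran-6-carboxylate
Product: 13 tert-butyl 4-[(6-formyl-2,2-diphenyl-1,3-benzodioxol-5-yl)methyl]-2-oxo-2H-pyran-6-carboxylate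
Conditions: Pd(dppf)Cl2 (5 mol%), CsF (3 equiv), 1,4-dioxane (dry), 70 °C
Reagents that add atoms: none
Why: In this sp2–sp3 Suzuki–Miyaura coupling the activated allylic-type bromide adds readily to palladium and has no β-hydrogen, and anhydrous fluoride activates the boronate without the hydroxide or water that would open the pyrone or protodeboronate the ortho-formyl boronate.

Step 9
Reactants: 13 tert-butyl 4-[(6-formyl-2,2-diphenyl-1,3-benzodioxol-5-yl)methyl]-2-oxo-2H-pyran-6-carboxylate; 14 di-tert-butyl fumarate
Product: 16 di-tert-butyl (1R,2S,3R,4R)-1-[6-(tert-butoxycarbonyl)-2-oxo-2H-pyran-4-yl]-4-hydroxy-6,7-(diphenylmethylenedioxy)-1,2,3,4-tetrahydronaphthalene-2,3-dicarboxylate, via (E,E)-hydroxy-o-quinodimethane photoenol 15 (not isolated)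
Conditions: Ti(OiPr)4 (2 equiv), (R,R)-TADDOL (2.2 equiv), toluene (degassed), 365 nm LED, 20 °C; 10% aqueous citric acid work-up
Reagents that add atoms: none
Why: Proposed new method: excitation of the aldehyde of 13 at 365 nm and 1,5-hydrogen transfer from the CH2 (activated by ring A and by the pyrone) should give dienol 15, whose oxygen binds the TADDOLate titanium centre that also holds one carbonyl of 14, and a concerted endo [4+2] cycloaddition then forms C1–C2 and C3–C4. The closest known reactions are the Ti(OiPr)4/TADDOL-mediated enantioselective photoenolization/Diels–Alder reactions of 2-methylbenzaldehydes with enones and the untemplated trapping of photoenols of 2-benzylbenzaldehydes by fumarates; combining a diarylmethane-type hydrogen donor with an acyclic fumarate diester on the chiral titanium template is untested. Ring B closes by intermolecular [4+2] annulation across the C4a–C8a bond, driven by rearomatization of ring A. C1 (R) is set by the dienol face left open by the TADDOL aryl groups; C4 is cis to C1 because OH and pyronyl both point outward on the diene, C3 is cis to C4 through the titanium bridge between the dienol oxygen and the adjacent ester carbonyl, and C2 is trans to C3 because the fumarate geometry is retained, so the C2 ester ends trans to the pyronyl group. The step needs enantiofacial and endo selectivity plus outward placement of the pyronyl group; these rest on two-point binding at titanium and on the size of the pyronyl group, while the 2-pyrone absorbs at shorter wavelength and is a poor thermal diene or dienophile at 20 °C.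

Step 10
Reactants: 16 di-tert-butyl (1R,2S,3R,4R)-1-[6-(tert-butoxycarbonyl)-2-oxo-2H-pyran-4-yl]-4-hydroxy-6,7-(diphenylmethylenedioxy)-1,2,3,4-tetrahydronaphthalene-2,3-dicarboxylate
Product: 17 di-tert-butyl (1R,2S)-1-[6-(tert-butoxycarbonyl)-2-oxo-2H-pyran-4-yl]-6,7-(diphenylmethylenedioxy)-1,2-dihydronaphthalene-2,3-dicarboxylate
Conditions: TFA (10 vol%), CH2Cl2, 0 °C, stopped at full conversion; toluene co-evaporation
Reagents that add atoms: none
Why: In this E1 dehydration the C4 hydroxyl ionizes to a benzylic cation stabilized by the para oxygen on C7 and loss of H3 gives the aryl- and ester-conjugated C3=C4 bond without touching C1 or C2, since no base is present; the tert-butyl esters cleave much more slowly under this dilute acid and any partial loss only anticipates step 11.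

Step 11
Reactants: 17 di-tert-butyl (1R,2S)-1-[6-(tert-butoxycarbonyl)-2-oxo-2H-pyran-4-yl]-6,7-(diphenylmethylenedioxy)-1,2-dihydronaphthalene-2,3-dicarboxylate
Product: 18 (1R,2S)-1-(6-carboxy-2-oxo-2H-pyran-4-yl)-6,7-dihydroxy-1,2-dihydronaphthalene-2,3-dicarboxylic acid
Conditions: TFA/H2O (9:1), 0.02 M, 23 °C; evaporate; C18 chromatography (H2O/MeCN, 0.1% HCO2H)
Reagents that add atoms: none
Why: Acidolysis of the three tert-butyl esters (loss of isobutene) and hydrolysis of the diphenylmethylene ketal (loss of benzophenone) should occur under one acidic regime that the pyrone and acrylate tolerate, and the trans C1/C2 arrangement, the more stable one, is not exposed to base.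

**Compound list**
1 | 2-bromo-4,5-dimethoxybenzaldehyde | COc1cc(Br)c(C=O)cc1OC | starting material
2 | 2-bromo-4,5-dihydroxybenzaldehyde | O=Cc1cc(O)c(O)cc1Br | intermediate
3 | dichlorodiphenylmethane | ClC(Cl)(c1ccccc1)c1ccccc1 | starting material
4 | 6-bromo-2,2-diphenyl-1,3-benzodioxole-5-carbaldehyde | O=Cc1cc2OC(c3ccccc3)(c3ccccc3)Oc2cc1Br | intermediate
5 | 2,2-diphenyl-6-(4,4,5,5-tetramethyl-1,3,2-dioxaborolan-2-yl)-1,3-benzodioxole-5-carbaldehyde | O=Cc1cc2OC(c3ccccc3)(c3ccccc3)Oc2cc1B1OC(C)(C)C(C)(C)O1 | intermediate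
6 | ethyl 3-methylbut-2-enoate | CC(C)=CC(=O)OCC | starting material
7 | diethyl oxalate | CCOC(=O)C(=O)OCC | starting material
8 | potassium (2Z,4Z)-1,6-diethoxy-4-methyl-1,6-dioxohexa-2,4-dien-2-olate | CCOC(=O)/C([O-])=C/C(C)=C\C(=O)OCC.[K+] | intermediate
9 | ethyl 4-methyl-2-oxo-2H-pyran-6-carboxylate | CCOC(=O)c1cc(C)cc(=O)o1 | intermediate (not isolated)
10 | 4-methyl-2-oxo-2H-pyran-6-carboxylic acid | Cc1cc(=O)oc(C(=O)O)c1 | intermediate
11 | tert-butyl 4-methyl-2-oxo-2H-pyran-6-carboxylate | Cc1cc(=O)oc(C(=O)OC(C)(C)C)c1 | intermediate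
12 | tert-butyl 4-(bromomethyl)-2-oxo-2H-pyran-6-carboxylate | BrCc1cc(=O)oc(C(=O)OC(C)(C)C)c1 | intermediate
13 | tert-butyl 4-[(6-formyl-2,2-diphenyl-1,3-benzodioxol-5-yl)methyl]-2-oxo-2H-pyran-6-carboxylate | O=Cc1cc2OC(c3ccccc3)(c3ccccc3)Oc2cc1Cc1cc(C(=O)OC(C)(C)C)oc(=O)c1 | intermediate
14 | di-tert-butyl fumarate | CC(C)(C)OC(=O)/C=C/C(=O)OC(C)(C)C | starting material
15 | tert-butyl 4-{(E)-[(6E)-6-(hydroxymethylidene)-2,2-diphenyl-1,3-benzodioxol-5(6H)-ylidene]methyl}-2-oxo-2H-pyran-6-carboxylate, the (E,E)-hydroxy-o-quinodimethane (photoenol of 13) | O/C=C1\C=C2OC(c3ccccc3)(c3ccccc3)OC2=C/C1=C\c1cc(C(=O)OC(C)(C)C)oc(=O)c1 | intermediate (not isolated)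
16 | di-tert-butyl (1R,2S,3R,4R)-1-[6-(tert-butoxycarbonyl)-2-oxo-2H-pyran-4-yl]-4-hydroxy-6,7-(diphenylmethylenedioxy)-1,2,3,4-tetrahydronaphthalene-2,3-dicarboxylate (1,2-trans, 2,3-trans, 3,4-cis) | O[C@H]1c2cc3OC(c4ccccc4)(c4ccccc4)Oc3cc2[C@@H](c2cc(C(=O)OC(C)(C)C)oc(=O)c2)[C@H](C(=O)OC(C)(C)C)[C@H]1C(=O)OC(C)(C)C | intermediate
17 | di-tert-butyl (1R,2S)-1-[6-(tert-butoxycarbonyl)-2-oxo-2H-pyran-4-yl]-6,7-(diphenylmethylenedioxy)-1,2-dihydronaphthalene-2,3-dicarboxylate | CC(C)(C)OC(=O)C1=Cc2cc3OC(c4ccccc4)(c4ccccc4)Oc3cc2[C@@H](c2cc(C(=O)OC(C)(C)C)oc(=O)c2)[C@@H]1C(=O)OC(C)(C)C | intermediate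
18 | (1R,2S)-1-(6-carboxy-2-oxo-2H-pyran-4-yl)-6,7-dihydroxy-1,2-dihydronaphthalene-2,3-dicarboxylic acid | O=C(O)C1=Cc2cc(O)c(O)cc2[C@@H](c2cc(C(=O)O)oc(=O)c2)[C@@H]1C(=O)O | target

**Step count**
Total: 11 steps. Longest linear sequence: 8 steps (steps 4–11, from 6 and 7).

**Steps most likely to fail**

Step 9. The titanium-bound dienol may add to the acyclic fumarate with poor enantiofacial or endo discrimination, or titanium alkoxide exchange may slowly attack the pyrone lactone during irradiation. The fallback sets out from 13 and 14: irradiation at 365 nm in degassed toluene without titanium, the known trapping of photoenols of 2-benzylbenzaldehydes by fumarates, should give the racemic 1,2-trans-2,3-trans-3,4-cis adduct. This is 16 together with its mirror image, di-tert-butyl (1S,2R,3S,4S)-1-[6-(tert-butoxycarbonyl)-2-oxo-2H-pyran-4-yl]-4-hydroxy-6,7-(diphenylmethylenedioxy)-1,2,3,4-tetrahydronaphthalene-2,3-dicarboxylate F1. Preparative chromatography on a chiral stationary phase separates the two, and the route is rejoined at 16.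

Step 8. Protodeboronation of the ortho-formyl boronate may outrun transmetalation, or the newly formed acidic CH2 may be alkylated a second time under the fluoride base. The fallback sets out from 4: stannylation with hexamethylditin (Pd(PPh3)4, toluene, 100 °C) should give 2,2-diphenyl-6-(trimethylstannyl)-1,3-benzodioxole-5-carbaldehyde F2. A base-free Stille coupling of this stannane with 12 (Pd2(dba)3, AsPh3, THF, 50 °C) comes back to the route at 13.

Step 7. Bromination may run on to the dibromomethyl stage or switch to ionic substitution at the ring CH positions. The fallback sets out from 11: Riley oxidation (SeO2, 1,4-dioxane, 100 °C) to tert-butyl 4-formyl-2-oxo-2H-pyran-6-carboxylate F3, then Luche reduction (NaBH4, CeCl3·7H2O, MeOH, −40 °C) to tert-butyl 4-(hydroxymethyl)-2-oxo-2H-pyran-6-carboxylate F4. Appel bromination (CBr4, PPh3, CH2Cl2, 0 °C) comes back to the route at 12.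

Further compounds
F1 | step 9 | di-tert-butyl (1S,2R,3S,4S)-1-[6-(tert-butoxycarbonyl)-2-oxo-2H-pyran-4-yl]-4-hydroxy-6,7-(diphenylmethylenedioxy)-1,2,3,4-tetrahydronaphthalene-2,3-dicarboxylate | O[C@@H]1c2cc3OC(c4ccccc4)(c4ccccc4)Oc3cc2[C@H](c2cc(C(=O)OC(C)(C)C)oc(=O)c2)[C@@H](C(=O)OC(C)(C)C)[C@@H]1C(=O)OC(C)(C)C
F2 | step 8 | 2,2-diphenyl-6-(trimethylstannyl)-1,3-benzodioxole-5-carbaldehyde | O=Cc1cc2OC(c3ccccc3)(c3ccccc3)Oc2cc1[Sn](C)(C)C
F3 | step 7 | tert-butyl 4-formyl-2-oxo-2H-pyran-6-carboxylate | O=Cc1cc(=O)oc(C(=O)OC(C)(C)C)c1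
F4 | step 7 | tert-butyl 4-(hydroxymethyl)-2-oxo-2H-pyran-6-carboxylate | OCc1cc(=O)oc(C(=O)OC(C)(C)C)c1
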